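**Assumption:** the SMILES is read as the threo (7S,8S) arylglycerol β-aryl ether (C7 = benzylic carbinol, C8 = ether carbon, C9 = CH2OH; ring A = guaiacyl ring, ring B = 4-hydroxy-2,6-dimethoxyphenoxy ring); TIPSO = tri(propan-2-yl)silyloxy, Ipc = isopinocampheyl from (−)-α-pinene.

## Retrosynthetic overview

1. Target 16 ⇐ bis-TIPS diol 15 (global desilylation) ⇐ homoallylic alcohol 13 (the vinyl group is a masked C9: oxidative cleavage, then reduction).
2. Key disconnection C7–C8: 13 ⇐ aldehyde 8 (C7, electrophile) + allyl aryl ether 6. The ether carbon C8 of 6 is made nucleophilic (α-oxygenated allyl anion, a reversed-polarity d1 synthon) and delivered as a (Z)-γ-aryloxyallyl-B(Ipc)2 reagent.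
3. That one step forms the C–C bond and both stereocentres (threo, 7S,8S), with the C8–O–aryl bond already in place.
4. 6 ⇐ syringaldehyde 1 + allyl bromide 2 (O-allylation, Dakin-type CHO → OH, silylation); 8 ⇐ vanillin 7.
5. No ring is formed: rings A and B are bought as vanillin and syringaldehyde.

## Route

**Step 1**
Reactants: 1 4-hydroxy-3,5-dimethoxybenzaldehyde (syringaldehyde); 2 3-bromoprop-1-ene (allyl bromide)
Product: 3 3,5-dimethoxy-4-(prop-2-en-1-yloxy)benzaldehyde
Conditions: 2 (1.2 equiv), K2CO3 (1.5 equiv), DMF, 60 °C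
Reagents that add atoms: none
Why: Williamson ether synthesis (SN2 of the phenoxide of 1 on the allylic bromide); no stereocentre is involved.

**Step 2**
Reactants: 3 3,5-dimethoxy-4-(prop-2-en-1-yloxy)benzaldehyde
Product: 5 3,5-dimethoxy-4-(prop-2-en-1-yloxy)phenol, via aryl formate 4 (not isolated)
Conditions: 30% H2O2 (1.3 equiv), H2SO4 (cat.), MeOH, rt
Reagents that add atoms: hydrogen peroxide, OO
Why: Acid-catalysed Dakin (Baeyer–Villiger-type) oxidation, in which the electron-rich trialkoxyaryl group migrates to oxygen to give formate 4, methanolysed in situ, while H2O2/acid leaves the deactivated allyl ether alkene alone.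

**Step 3**
Reactants: 5 3,5-dimethoxy-4-(prop-2-en-1-yloxy)phenol
Product: 6 [3,5-dimethoxy-4-(prop-2-en-1-yloxy)phenoxy]tri(propan-2-yl)silane
Conditions: TIPSCl (1.1 equiv), imidazole (2 equiv), DMF, rt
Reagents that add atoms: chlorotri(propan-2-yl)silane (TIPSCl), CC(C)[Si](Cl)(C(C)C)C(C)C
Why: Phenol O-silylation; TIPS is chosen because it survives sec-BuLi and shields the two flanking ring positions from ortho-lithiation in step 5.

**Step 4**
Reactants: 7 4-hydroxy-3-methoxybenzaldehyde (vanillin)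
Product: 8 3-methoxy-4-{[tri(propan-2-yl)silyl]oxy}benzaldehyde
Conditions: TIPSCl (1.1 equiv), imidazole (2 equiv), DMF, rt
Reagents that add atoms: chlorotri(propan-2-yl)silane (TIPSCl), CC(C)[Si](Cl)(C(C)C)C(C)C
Why: Phenol O-silylation, which removes the acidic OH that would destroy the allylborane and keeps the aldehyde electrophilic.

**Step 5**
Reactants: 6 [3,5-dimethoxy-4-(prop-2-en-1-yloxy)phenoxy]tri(propan-2-yl)silane; 8 3-methoxy-4-{[tri(propan-2-yl)silyl]oxy}benzaldehyde
Product: 13 (1S,2S)-2-[2,6-dimethoxy-4-(TIPSO)phenoxy]-1-[3-methoxy-4-(TIPSO)phenyl]but-3-en-1-ol, via allyllithium 9 (not isolated), via borate complex 10 (not isolated), via allylborane 11 (not isolated), via borinate ester 12 (not isolated)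
Conditions: 6 (1.4 equiv), sec-BuLi (1.3 equiv), THF, −78 °C; (+)-Ipc2BOMe (1.5 equiv), −78 °C; BF3·OEt2 (1.8 equiv), then 8 (1.0 equiv), −78 °C → rt; aq NaOAc, 30% H2O2
Reagents that add atoms: none
Why: Proposed new method: sec-BuLi removes the allylic proton next to oxygen of 6 (the ring positions beside the silyl ether are shielded by TIPS), Li–O chelation fixes the Z geometry, boron is placed on the unsubstituted terminus, and the resulting (Z)-γ-aryloxyallylborane 11 adds to 8 through a closed Zimmerman–Traxler chair in which the Z aryloxy group sits axial (syn, i.e. threo pair) and the (−)-α-pinene-derived Ipc groups direct attack to the Re face of the aldehyde (7S, hence 8S), so the ether carbon reacts as an α-oxygenated carbanion with the aldehyde carbon; closest known reaction type: Brown (Z)-γ-alkoxyallylboration with Ipc2B reagents, not yet shown for a 2,6-disubstituted aryloxy group.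

**Step 6**
Reactants: 13 (1S,2S)-2-[2,6-dimethoxy-4-(TIPSO)phenoxy]-1-[3-methoxy-4-(TIPSO)phenyl]but-3-en-1-ol
Product: 15 (1S,2S)-2-[2,6-dimethoxy-4-(TIPSO)phenoxy]-1-[3-methoxy-4-(TIPSO)phenyl]propane-1,3-diol, via aldehyde 14 (not isolated)
Conditions: OsO4 (2 mol %), NaIO4 (4 equiv), 2,6-lutidine (2 equiv), dioxane/H2O 3:1, rt; filter, then MeOH, NaBH4 (excess), 0 °C
Reagents that add atoms: osmium tetroxide, O=[Os](=O)(=O)=O; sodium periodate, [Na+].[O-]I(=O)(=O)=O
Why: Lemieux–Johnson oxidative cleavage (OsO4 dihydroxylation, periodate glycol cleavage) with in situ borohydride reduction turns the vinyl group into CH2OH without touching C7 or C8, provided aldehyde 14 is reduced before C8 enolises; the silyl-capped, very electron-rich arenes are inert to periodate, unlike to ozone.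

**Step 7**
Reactants: 15 (1S,2S)-2-[2,6-dimethoxy-4-(TIPSO)phenoxy]-1-[3-methoxy-4-(TIPSO)phenyl]propane-1,3-diol
Product: 16 (1S,2S)-1-(4-hydroxy-3-methoxyphenyl)-2-(4-hydroxy-2,6-dimethoxyphenoxy)propane-1,3-diol
Conditions: TBAF (2.4 equiv), AcOH (2.4 equiv), THF, 0 °C → rt
Reagents that add atoms: none
Why: Fluoride-induced cleavage of both aryl Si–O bonds (desilylation), buffered with AcOH so the p-hydroxybenzyl alcohol does not ionise to a quinone methide and C7/C8 keep their configuration.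

## Compound list

1 | 4-hydroxy-3,5-dimethoxybenzaldehyde (syringaldehyde) | COc1cc(C=O)cc(OC)c1O | starting material
2 | 3-bromoprop-1-ene (allyl bromide) | C=CCBr | starting material
3 | 3,5-dimethoxy-4-(prop-2-en-1-yloxy)benzaldehyde | COc1cc(C=O)cc(OC)c1OCC=C | intermediate
4 | 3,5-dimethoxy-4-(prop-2-en-1-yloxy)phenyl formate | COc1cc(OC=O)cc(OC)c1OCC=C | intermediate (not isolated)
5 | 3,5-dimethoxy-4-(prop-2-en-1-yloxy)phenol | COc1cc(O)cc(OC)c1OCC=C | intermediate
6 | [3,5-dimethoxy-4-(prop-2-en-1-yloxy)phenoxy]tri(propan-2-yl)silane | COc1cc(O[Si](C(C)C)(C(C)C)C(C)C)cc(OC)c1OCC=C | intermediate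
7 | 4-hydroxy-3-methoxybenzaldehyde (vanillin) | COc1cc(C=O)ccc1O | starting material
8 | 3-methoxy-4-{[tri(propan-2-yl)silyl]oxy}benzaldehyde | COc1cc(C=O)ccc1O[Si](C(C)C)(C(C)C)C(C)C | intermediate
9 | {(2Z)-3-[2,6-dimethoxy-4-(TIPSO)phenoxy]prop-2-en-1-yl}lithium | [Li]C/C=C\Oc1c(OC)cc(O[Si](C(C)C)(C(C)C)C(C)C)cc1OC | intermediate (not isolated)
10 | lithium {(2Z)-3-[2,6-dimethoxy-4-(TIPSO)phenoxy]prop-2-en-1-yl}(methoxy)bis(isopinocampheyl)borate | [Li+].CO[B-](C/C=C\Oc1c(OC)cc(O[Si](C(C)C)(C(C)C)C(C)C)cc1OC)([C@H]1C[C@H]2C[C@@H]([C@@H]1C)C2(C)C)[C@H]1C[C@H]2C[C@@H]([C@@H]1C)C2(C)C | intermediate (not isolated)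
11 | {(2Z)-3-[2,6-dimethoxy-4-(TIPSO)phenoxy]prop-2-en-1-yl}bis(isopinocampheyl)borane | B(C/C=C\Oc1c(OC)cc(O[Si](C(C)C)(C(C)C)C(C)C)cc1OC)([C@H]1C[C@H]2C[C@@H]([C@@H]1C)C2(C)C)[C@H]1C[C@H]2C[C@@H]([C@@H]1C)C2(C)C | intermediate (not isolated)
12 | bis(isopinocampheyl)borinate ester of 13 (O–B at the C7 oxygen) | COc1cc([C@H](OB([C@H]2C[C@H]3C[C@@H]([C@@H]2C)C3(C)C)[C@H]2C[C@H]3C[C@@H]([C@@H]2C)C3(C)C)[C@H](C=C)Oc2c(OC)cc(O[Si](C(C)C)(C(C)C)C(C)C)cc2OC)ccc1O[Si](C(C)C)(C(C)C)C(C)C | intermediate (not isolated)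
13 | (1S,2S)-2-[2,6-dimethoxy-4-(TIPSO)phenoxy]-1-[3-methoxy-4-(TIPSO)phenyl]but-3-en-1-ol | COc1cc([C@H](O)[C@H](C=C)Oc2c(OC)cc(O[Si](C(C)C)(C(C)C)C(C)C)cc2OC)ccc1O[Si](C(C)C)(C(C)C)C(C)C | intermediate
14 | (2R,3S)-2-[2,6-dimethoxy-4-(TIPSO)phenoxy]-3-hydroxy-3-[3-methoxy-4-(TIPSO)phenyl]propanal | COc1cc([C@H](O)[C@H](C=O)Oc2c(OC)cc(O[Si](C(C)C)(C(C)C)C(C)C)cc2OC)ccc1O[Si](C(C)C)(C(C)C)C(C)C | intermediate (not isolated)
15 | (1S,2S)-2-[2,6-dimethoxy-4-(TIPSO)phenoxy]-1-[3-methoxy-4-(TIPSO)phenyl]propane-1,3-diol | COc1cc([C@H](O)[C@H](CO)Oc2c(OC)cc(O[Si](C(C)C)(C(C)C)C(C)C)cc2OC)ccc1O[Si](C(C)C)(C(C)C)C(C)C | intermediate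
16 | (1S,2S)-1-(4-hydroxy-3-methoxyphenyl)-2-(4-hydroxy-2,6-dimethoxyphenoxy)propane-1,3-diol | COc1cc([C@H](O)[C@H](CO)Oc2c(OC)cc(O)cc2OC)ccc1O | target

## Step count and risks

Total steps: 7. Longest linear sequence: 6 (steps 1, 2, 3, 5, 6, 7; step 4 is the one-step side branch).

**Most likely to fail**

1. **Step 5 (key step).** The hindered, electron-rich aryloxy group may slow the addition or erode Z geometry and facial control, and ring lithiation could compete with allylic deprotonation. The fallback sets out from 6 (with 8) and comes back at 13. Lithiated 6 is quenched with 2-isopropoxy-4,4,5,5-tetramethyl-1,3,2-dioxaborolane to give the isolable 2-{(2Z)-3-[2,6-dimethoxy-4-(TIPSO)phenoxy]prop-2-en-1-yl}-4,4,5,5-tetramethyl-1,3,2-dioxaborolane F1, whose geometry and purity can be checked. F1 is then added to 8 under a chiral phosphoric acid catalyst, (R)-TRIP (5 mol %, toluene, −30 °C), so the catalyst and not a stoichiometric borane picks the aldehyde face while the closed chair still gives the threo pair. The first-formed pinacol borate ester of 13 F2 is hydrolysed on work-up to 13; the enantiomeric acid is used if the facial sense proves opposite.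

2. **Step 6.** Aldehyde 14 (α-aryloxy, β-hydroxy) can epimerise at C8 or undergo retro-aldol during hours at rt with 2,6-lutidine. The fallback sets out from 13 and comes back at 15. Dihydroxylation alone (OsO4 cat., N-methylmorpholine N-oxide, acetone/H2O) gives the isolated (2RS,3R,4S)-3-[2,6-dimethoxy-4-(TIPSO)phenoxy]-4-[3-methoxy-4-(TIPSO)phenyl]butane-1,2,4-triol F3. F3 is then cleaved with NaIO4 in THF/pH 7 buffer at 0 °C within minutes and NaBH4 is added at once, so the aldehyde exists only briefly in a base-free medium before it becomes 15.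

3. **Step 2.** Hydride migration (ester formation) or over-oxidation of the electron-rich phenol may lower the yield in the presence of the allyl ether. The fallback sets out from 1 and comes back at 6. Classical alkaline Dakin oxidation of 1 itself (H2O2, aq NaOH, under N2, then acid) gives 2,6-dimethoxybenzene-1,4-diol F4. TIPSCl/imidazole then silylates only the unhindered hydroxyl to give 2,6-dimethoxy-4-{[tri(propan-2-yl)silyl]oxy}phenol F5. Allylation of the remaining hindered hydroxyl with 2 (K2CO3, acetone, reflux) gives 6, so the oxidation is done before any alkene is present.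

## Further compounds

F1 | step 5 | 2-{(2Z)-3-[2,6-dimethoxy-4-(TIPSO)phenoxy]prop-2-en-1-yl}-4,4,5,5-tetramethyl-1,3,2-dioxaborolane | CC1(C)OB(C/C=C\Oc2c(OC)cc(O[Si](C(C)C)(C(C)C)C(C)C)cc2OC)OC1(C)C
F2 | step 5 | pinacol borate ester of 13 (O–B at the C7 oxygen) | COc1cc([C@H](OB2OC(C)(C)C(C)(C)O2)[C@H](C=C)Oc2c(OC)cc(O[Si](C(C)C)(C(C)C)C(C)C)cc2OC)ccc1O[Si](C(C)C)(C(C)C)C(C)C
F3 | step 6 | (2RS,3R,4S)-3-[2,6-dimethoxy-4-(TIPSO)phenoxy]-4-[3-methoxy-4-(TIPSO)phenyl]butane-1,2,4-triol | COc1cc([C@H](O)[C@H](C(O)CO)Oc2c(OC)cc(O[Si](C(C)C)(C(C)C)C(C)C)cc2OC)ccc1O[Si](C(C)C)(C(C)C)C(C)C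
F4 | step 2 | 2,6-dimethoxybenzene-1,4-diol | COc1cc(O)cc(OC)c1O
F5 | step 2 | 2,6-dimethoxy-4-{[tri(propan-2-yl)silyl]oxy}phenol | COc1cc(O[Si](C(C)C)(C(C)C)C(C)C)cc(OC)c1O
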